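**Retrosynthetic overview**
- The all-cis oxolane comes from a 2,3,4-trisubstituted 3-(hydroxymethyl)furan by one enantioselective all-cis hydrogenation that sets C2, C3 and C4 together (last step).
- The furylmethanol comes from a furan-3-carboxylate, made by copper-catalysed ring expansion of a cyclopropenyl aryl ketone (three- to five-membered ring); the ketone oxygen closes on the unsubstituted ring carbon, giving 2-aryl, 3-ester, 4-benzyl, 5-H.
- The cyclopropenyl ketone comes from a rhodium carbenoid (α-diazo-β-keto ester) and a 3-arylprop-1-yne.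
- The diazo keto ester comes from 3,4,5-trimethoxybenzaldehyde (built from p-cresol) and ethyl diazoacetate; the alkyne comes from catechol and methoxyallene.
- Ring order: the cyclopropene is formed first, expanded to the furan, and the furan is reduced last to the oxolane.

Assumption: the SMILES is read as the all-cis (2R,3R,4R) oxolane. Which antipode of the chiral ligand in the last step gives this enantiomer has to be fixed by experiment; the route is written for the antipode that does.

**Step 1**
Reactants: 1 4-methylphenol (p-cresol)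
Product: 4 3,5-dibromo-4-hydroxybenzaldehyde, via dibromocresol 2 (not isolated), via benzal bromide 3 (not isolated)
Conditions: Br2 (2 equiv), o-dichlorobenzene, 30 °C; Br2 (2 equiv), 155 °C; then H2O, 100 °C
Reagents that add atoms: bromine (BrBr); water (O)
Why: Electrophilic aromatic bromination at both positions ortho to OH, then side-chain dibromination of the methyl group and hydrolysis of the gem-dibromide to the aldehyde (known technical sequence).

**Step 2**
Reactants: 4 3,5-dibromo-4-hydroxybenzaldehyde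
Product: 6 3,4,5-trimethoxybenzaldehyde, via sodium syringaldehyde phenolate 5 (not isolated)
Conditions: NaOMe (4 equiv), CuCl (10 mol %), MeOH/DMF, 110 °C; then Me2SO4 (2.5 equiv), 50 °C
Reagents that add atoms: sodium methoxide ([Na+].[O-]C); dimethyl sulfate (COS(=O)(=O)OC)
Why: Copper-catalysed Ullmann-type methoxylation of both aryl bromides, then Williamson O-methylation of the phenolate in the same pot.

**Step 3**
Reactants: 6 3,4,5-trimethoxybenzaldehyde; 7 ethyl diazoacetate
Product: 9 ethyl 2-diazo-3-oxo-3-(3,4,5-trimethoxyphenyl)propanoate, via diazo hydroxy ester 8 (not isolated)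
Conditions: DBU (20 mol %), DMSO, 25 °C; then IBX (2 equiv), 25 °C
Reagents that add atoms: none
Why: DBU-catalysed aldol-type addition of the diazoacetate C–H to the aldehyde, then IBX oxidation of the carbinol to the ketone, which removes the only stereocentre.

**Step 4**
Reactants: 10 benzene-1,2-diol (catechol)
Product: 11 1,2-dimethoxybenzene
Conditions: Me2SO4 (2.2 equiv), NaOH, H2O, 40 to 90 °C
Reagents that add atoms: dimethyl sulfate (COS(=O)(=O)OC)
Why: Double Williamson ether synthesis on the bis-phenolate.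

**Step 5**
Reactants: 11 1,2-dimethoxybenzene
Product: 12 4-bromo-1,2-dimethoxybenzene
Conditions: NBS (1.0 equiv), MeCN, 25 °C
Reagents that add atoms: N-bromosuccinimide (O=C1CCC(=O)N1Br)
Why: Electrophilic aromatic bromination, para to one methoxy group, gives only the 4-bromo isomer.

**Step 6**
Reactants: 12 4-bromo-1,2-dimethoxybenzene; 13 methoxyallene
Product: 15 1,2-dimethoxy-4-(prop-2-yn-1-yl)benzene, via aryl Grignard reagent 14 (not isolated)
Conditions: Mg, THF, reflux; then 13, CuBr (5 mol %), Et2O/THF, −20 to 20 °C; aq NH4Cl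
Reagents that add atoms: none
Why: Grignard formation, then copper-catalysed SN2′ substitution of methoxyallene with loss of methoxide gives the terminal propargyl arene.

**Step 7**
Reactants: 9 ethyl 2-diazo-3-oxo-3-(3,4,5-trimethoxyphenyl)propanoate; 15 1,2-dimethoxy-4-(prop-2-yn-1-yl)benzene
Product: 17 ethyl 4-(3,4-dimethoxybenzyl)-2-(3,4,5-trimethoxyphenyl)furan-3-carboxylate, via cyclopropenyl ketone 16 (not isolated)
Conditions: Rh2(OAc)4 (1 mol %), 15 (3 equiv), CH2Cl2, 25 °C, slow addition of 9; evaporate; then CuI (10 mol %), MeCN, 80 °C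
Reagents that add atoms: none
Why: Rhodium-carbenoid cyclopropenation of the terminal alkyne, then copper-catalysed ring-opening cycloisomerisation of the cyclopropenyl ketone (ring expansion, three- to five-membered, not pericyclic). The C1–C3(H) bond is cleaved and the ketone oxygen closes on the unsubstituted carbon, which puts benzyl at C4 and H at C5; no stereocentre remains.

**Step 8**
Reactants: 17 ethyl 4-(3,4-dimethoxybenzyl)-2-(3,4,5-trimethoxyphenyl)furan-3-carboxylate
Product: 18 [4-(3,4-dimethoxybenzyl)-2-(3,4,5-trimethoxyphenyl)furan-3-yl]methanol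
Conditions: i-Bu2AlH (2.5 equiv), CH2Cl2, −78 to 0 °C; aq potassium sodium tartrate (neutral work-up)
Reagents that add atoms: none
Why: Hydride reduction of the ester to the primary alcohol; the furan and aryl ethers are inert, and the acid-sensitive furylmethanol is kept away from acid.

**Step 9**
Reactants: 18 [4-(3,4-dimethoxybenzyl)-2-(3,4,5-trimethoxyphenyl)furan-3-yl]methanol
Product: 19 [(2R,3R,4R)-4-(3,4-dimethoxybenzyl)-2-(3,4,5-trimethoxyphenyl)oxolan-3-yl]methanol (target)
Conditions: Ru(cod)(2-methylallyl)2 (5 mol %), chiral SINpEt·HBF4 (10 mol %, of the sense that gives 19; SINpEt = 1,3-bis[1-(naphthalen-1-yl)ethyl]-4,5-dihydroimidazol-2-ylidene), KOtBu (12 mol %), hexane, 70 °C; then 18, H2 (100 bar), toluene/hexane, 40 °C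
Reagents that add atoms: none
Why: Proposed new method: enantioselective complete hydrogenation of a 2,3,4-trisubstituted furan by a chiral divalent ruthenium bis(N-heterocyclic carbene) catalyst. The electron-rich ruthenium hydride first reduces the less hindered C4=C5 bond inside the chiral pocket (enantio-determining, sets C4). The resulting 2-aryl-3-(hydroxymethyl)-4,5-dihydrofuran has an aryl enol ether C2=C3 bond that the allylic OH can hold on ruthenium, and it takes the second H2 on the same face, anti to the new C4 benzyl group. Catalyst and substrate control therefore both give the all-cis (2R,3R,4R) product, with C2, C3 and C4 fixed in this step. The closest known reaction type is the ruthenium–NHC asymmetric cis-hydrogenation of 2,5- and 2,4-disubstituted furans and of benzofurans; it has not been shown for a 2,3,4-trisubstituted furan with a tetrasubstituted C2=C3 bond.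

**Compound list**
1 | 4-methylphenol (p-cresol) | Cc1ccc(O)cc1 | starting material
2 | 2,6-dibromo-4-methylphenol | Cc1cc(Br)c(O)c(Br)c1 | intermediate
3 | 2,6-dibromo-4-(dibromomethyl)phenol | BrC(Br)c1cc(Br)c(O)c(Br)c1 | intermediate
4 | 3,5-dibromo-4-hydroxybenzaldehyde | O=Cc1cc(Br)c(O)c(Br)c1 | intermediate
5 | sodium 4-formyl-2,6-dimethoxyphenolate | [Na+].[O-]c1c(OC)cc(C=O)cc1OC | intermediate
6 | 3,4,5-trimethoxybenzaldehyde | COc1cc(C=O)cc(OC)c1OC | intermediate
7 | ethyl diazoacetate | CCOC(=O)C=[N+]=[N-] | starting material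
8 | ethyl 2-diazo-3-hydroxy-3-(3,4,5-trimethoxyphenyl)propanoate (racemic) | CCOC(=O)C(=[N+]=[N-])C(O)c1cc(OC)c(OC)c(OC)c1 | intermediate
9 | ethyl 2-diazo-3-oxo-3-(3,4,5-trimethoxyphenyl)propanoate | CCOC(=O)C(=[N+]=[N-])C(=O)c1cc(OC)c(OC)c(OC)c1 | intermediate
10 | benzene-1,2-diol (catechol) | Oc1ccccc1O | starting material
11 | 1,2-dimethoxybenzene | COc1ccccc1OC | intermediate
12 | 4-bromo-1,2-dimethoxybenzene | COc1ccc(Br)cc1OC | intermediate
13 | methoxyallene (methoxypropa-1,2-diene) | COC=C=C | starting material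
14 | (3,4-dimethoxyphenyl)magnesium bromide | COc1ccc([Mg]Br)cc1OC | intermediate
15 | 1,2-dimethoxy-4-(prop-2-yn-1-yl)benzene | C#CCc1ccc(OC)c(OC)c1 | intermediate
16 | ethyl 2-(3,4-dimethoxybenzyl)-1-(3,4,5-trimethoxybenzoyl)cycloprop-2-ene-1-carboxylate (racemic) | CCOC(=O)C1(C(=O)c2cc(OC)c(OC)c(OC)c2)C=C1Cc1ccc(OC)c(OC)c1 | intermediate
17 | ethyl 4-(3,4-dimethoxybenzyl)-2-(3,4,5-trimethoxyphenyl)furan-3-carboxylate | CCOC(=O)c1c(Cc2ccc(OC)c(OC)c2)coc1-c1cc(OC)c(OC)c(OC)c1 | intermediate
18 | [4-(3,4-dimethoxybenzyl)-2-(3,4,5-trimethoxyphenyl)furan-3-yl]methanol | OCc1c(Cc2ccc(OC)c(OC)c2)coc1-c1cc(OC)c(OC)c(OC)c1 | intermediate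
19 | [(2R,3R,4R)-4-(3,4-dimethoxybenzyl)-2-(3,4,5-trimethoxyphenyl)oxolan-3-yl]methanol, all-cis | COc1ccc(C[C@H]2CO[C@@H](c3cc(OC)c(OC)c(OC)c3)[C@H]2CO)cc1OC | target

**Step count and risks**
Total steps: 9. Longest linear sequence: 6 steps (1, 2, 3, 7, 8, 9 from p-cresol; equally 4, 5, 6, 7, 8, 9 from catechol).

Three steps most likely to fail:

Step 9 (the proposed new hydrogenation). The tetrasubstituted C2=C3 bond may stop at the dihydrofuran stage, or the enantioselectivity may be low. The fallback uses known chemistry, sets out from 18 and comes back at 19. Furan 18 is hydrogenated over rhodium on Al2O3 (5 wt % Rh, H2 4 bar, EtOAc, 25 °C), a known all-cis furan reduction, to the racemic all-cis alcohol F1. Acylation with (1S)-(−)-camphanic chloride (Et3N, DMAP, CH2Cl2) gives two diastereomeric esters, the (2R,3R,4R) camphanate F2 and the (2S,3S,4S) camphanate F3, which are separated by chromatography and crystallisation. Methanolysis of F2 (K2CO3, MeOH, 25 °C) returns 19.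

Step 7 (cyclopropenation and ring expansion). The rhodium catalyst may isomerise 16 to the 2,3,5-substituted furan, or the carbenoid may attack the dimethoxyarene. The fallback sets out from 12 and 9 and comes back at 17, keeping a three- to five-membered ring expansion but on a cyclopropane. Grignard reagent 14, made from 12 as in step 6, is allylated with allyl bromide (THF, 0 °C) to 4-allyl-1,2-dimethoxybenzene F4. Rh2(OAc)4-catalysed cyclopropanation of F4 with 9 gives ethyl 2-(3,4-dimethoxybenzyl)-1-(3,4,5-trimethoxybenzoyl)cyclopropane-1-carboxylate F5. Iodide-catalysed Cloke–Wilson ring expansion (NaI, DMF, 120 °C; SN2 opening at the unsubstituted CH2 and O-closure at the same carbon) gives ethyl 4-(3,4-dimethoxybenzyl)-2-(3,4,5-trimethoxyphenyl)-4,5-dihydrofuran-3-carboxylate F6. DDQ (dioxane, 80 °C) dehydrogenates F6 to 17.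

Step 3 (one-pot aldol addition and oxidation). The addition of ethyl diazoacetate to the electron-rich aldehyde is reversible and may give low conversion. The fallback sets out from 6 and 7 and comes back at 9. NbCl5-catalysed Roskamp homologation of 6 with 7 (CH2Cl2, 25 °C) gives ethyl 3-oxo-3-(3,4,5-trimethoxyphenyl)propanoate F7. Regitz diazo transfer (4-acetamidobenzenesulfonyl azide, Et3N, MeCN, 25 °C) converts F7 into 9.

**Further compounds**
F1 | step 9 | racemic all-cis [4-(3,4-dimethoxybenzyl)-2-(3,4,5-trimethoxyphenyl)oxolan-3-yl]methanol (1:1 mixture of 19 and its enantiomer) | COc1ccc(C[C@H]2CO[C@@H](c3cc(OC)c(OC)c(OC)c3)[C@H]2CO)cc1OC.COc1ccc(C[C@@H]2CO[C@H](c3cc(OC)c(OC)c(OC)c3)[C@@H]2CO)cc1OC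
F2 | step 9 | [(2R,3R,4R)-4-(3,4-dimethoxybenzyl)-2-(3,4,5-trimethoxyphenyl)oxolan-3-yl]methyl (1S,4R)-camphanate | COc1ccc(C[C@H]2CO[C@@H](c3cc(OC)c(OC)c(OC)c3)[C@H]2COC(=O)[C@@]56CC[C@@](C)(C(=O)O5)C6(C)C)cc1OC
F3 | step 9 | [(2S,3S,4S)-4-(3,4-dimethoxybenzyl)-2-(3,4,5-trimethoxyphenyl)oxolan-3-yl]methyl (1S,4R)-camphanate | COc1ccc(C[C@@H]2CO[C@H](c3cc(OC)c(OC)c(OC)c3)[C@@H]2COC(=O)[C@@]56CC[C@@](C)(C(=O)O5)C6(C)C)cc1OC
F4 | step 7 | 4-allyl-1,2-dimethoxybenzene | C=CCc1ccc(OC)c(OC)c1
F5 | step 7 | ethyl 2-(3,4-dimethoxybenzyl)-1-(3,4,5-trimethoxybenzoyl)cyclopropane-1-carboxylate (racemic) | CCOC(=O)C1(C(=O)c2cc(OC)c(OC)c(OC)c2)CC1Cc1ccc(OC)c(OC)c1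
F6 | step 7 | ethyl 4-(3,4-dimethoxybenzyl)-2-(3,4,5-trimethoxyphenyl)-4,5-dihydrofuran-3-carboxylate (racemic) | CCOC(=O)C1=C(c2cc(OC)c(OC)c(OC)c2)OCC1Cc1ccc(OC)c(OC)c1
F7 | step 3 | ethyl 3-oxo-3-(3,4,5-trimethoxyphenyl)propanoate | CCOC(=O)CC(=O)c1cc(OC)c(OC)c(OC)c1
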